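**Plan**

- Retrosynthesis: the C2–H bond is traced back to a C2 methyl ketal. The pyran ring is then opened at C3–C4 and O1–C2 into an ortho-quinone methide and 2-methoxypropene. The carbinol that masks the quinone methide is cut at its naphthyl–carbon bond into 1-bromo-4,5-dimethoxynaphthalene and 2,6-dihydroxybenzaldehyde.
- Enabling feature: C4 is a diarylmethine on a resorcinol ring whose two ortho carbons both carry oxygen (C8a with O1, C5 with the hydroxyl). The carbinol can therefore give one ortho-quinone methide only, and either oxygen closes to the same chroman.
- Forward: both aromatic systems are bought and joined at the future C4 by aryllithium addition to the bis-allyl ether of the aldehyde. The allyl groups are then removed, and the pyran ring, the only ring made, closes in the [4+2] step.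
- Stereochemistry: C4 (S) comes from the chiral phosphoric acid in the cycloaddition. C2 (S) comes last, from hydride delivery to the C2 oxocarbenium ion on the face away from the C4 naphthyl group, which places methyl and naphthyl cis.

Key step: step 5

Assumption: the (R)-configured catalyst is taken to expose the face of the quinone methide that leads to 4S; if the sense proves opposite, the (S)-catalyst is used and nothing else changes.
Assumption: the ketal from the key step is drawn as its (2S,4S) epimer for bookkeeping only; either C2 epimer or a mixture serves, because C2 becomes trigonal again in the last step.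

**Route**

Step 1
Reactants: 1 1,8-dimethoxynaphthalene
Product: 2 1-bromo-4,5-dimethoxynaphthalene
Conditions: NBS (1.0 equiv), MeCN, 0 °C to rt, dark
Reagents that add atoms: N-bromosuccinimide, O=C1CCC(=O)N1Br
Why: Electrophilic aromatic bromination, in which the carbon para to a methoxy group is the most activated and least hindered site and one equivalent of NBS in a polar solvent should stop at the monobromide.

Step 2
Reactants: 3 2,6-dihydroxybenzaldehyde
Product: 4 2,6-bis(prop-2-en-1-yloxy)benzaldehyde
Conditions: allyl bromide (2.5 equiv), K2CO3 (3 equiv), DMF, 60 °C
Reagents that add atoms: allyl bromide, C=CCBr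
Why: Williamson etherification of both phenols, chosen because allyl ethers survive an aryllithium and can later be removed without acid, which the ionisation-prone diarylcarbinol made afterwards would not tolerate.

Step 3
Reactants: 2 1-bromo-4,5-dimethoxynaphthalene; 4 2,6-bis(prop-2-en-1-yloxy)benzaldehyde
Product: 6 [2,6-bis(prop-2-en-1-yloxy)phenyl](4,5-dimethoxynaphthalen-1-yl)methanol (racemic), via aryllithium 5 (not isolated)
Conditions: 2, n-BuLi (1.05 equiv), THF, –78 °C; then 4, –78 to –40 °C; H2O
Reagents that add atoms: none
Why: Bromine–lithium exchange outruns any deprotonation at –78 °C and the aryllithium adds 1,2 to the aldehyde, the carbinol centre being left racemic because it becomes trigonal in the key step.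

Step 4
Reactants: 6 [2,6-bis(prop-2-en-1-yloxy)phenyl](4,5-dimethoxynaphthalen-1-yl)methanol
Product: 7 2-[(4,5-dimethoxynaphthalen-1-yl)(hydroxy)methyl]benzene-1,3-diol (racemic)
Conditions: Pd(PPh3)4 (5 mol %), morpholine (10 equiv), THF, rt, argon
Reagents that add atoms: none
Why: Tsuji–Trost deallylation, in which zerovalent palladium ionises each aryl allyl ether to a π-allyl complex and a phenoxide, morpholine captures the allyl group, and the neutral to basic medium leaves the acid-labile diarylcarbinol untouched.

Step 5
Reactants: 7 2-[(4,5-dimethoxynaphthalen-1-yl)(hydroxy)methyl]benzene-1,3-diol; 8 2-methoxypropene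
Product: 10 (2S,4S)-4-(4,5-dimethoxynaphthalen-1-yl)-2-methoxy-2-methyl-3,4-dihydro-2H-chromen-5-ol, via ortho-quinone methide 9 (not isolated)
Conditions: (R)-TRIP [(R)-3,3'-bis(2,4,6-triisopropylphenyl)-1,1'-binaphthyl-2,2'-diyl hydrogen phosphate] (10 mol %), 8 (3 equiv), 4 Å MS, toluene, –20 °C
Reagents that add atoms: none
Why: The phosphoric acid protonates the carbinol, water leaves with the push of the 4-methoxynaphthyl group and of either ortho hydroxyl, and ortho-quinone methide 9 stays bound to the chiral phosphate through its carbonyl oxygen and its remaining ortho hydroxyl. Enol ether 8 then adds across the methide carbon and the carbonyl oxygen in a concerted, asynchronous inverse-electron-demand oxa-Diels–Alder reaction in which C3–C4 bonding runs ahead of O1–C2 bonding. The closest known reaction type is the chiral phosphoric acid-catalysed [4+2] cycloaddition of ortho-quinone methides, made in the flask from ortho-hydroxybenzhydrols, with enol ethers and other electron-rich alkenes. The pyran ring closes by intermolecular [4+2] cycloaddition, four atoms (O1, C8a, C4a, C4) coming from 9 and two (C2, C3) from the enol ether. C4 is set by the catalyst, whose 3,3'-aryl groups block one face of the bound methide, whereas the ketal carbon C2 follows the endo/exo preference and is of no consequence. The step needs enantiofacial selectivity at C4 and head-to-tail regiochemistry: the two-point contact of carbonyl oxygen and free hydroxyl to the phosphate secures the first, the polarity of the enol ether the second, and the twofold symmetry of the resorcinol ring removes any choice of which oxygen becomes O1.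

Step 6
Reactants: 10 (2S,4S)-4-(4,5-dimethoxynaphthalen-1-yl)-2-methoxy-2-methyl-3,4-dihydro-2H-chromen-5-ol
Product: 12 (2S,4S)-4-(4,5-dimethoxynaphthalen-1-yl)-2-methyl-3,4-dihydro-2H-chromen-5-ol (cladonaphchrom B), via oxocarbenium ion 11 (not isolated)
Conditions: Et3SiH (5 equiv), BF3·OEt2 (2 equiv), CH2Cl2, –78 to –40 °C; then aq NaHCO3
Reagents that add atoms: none
Why: Ionic hydrogenation of a ketal, in which BF3 removes the methoxy group to give oxocarbenium ion 11 and Et3SiH delivers hydride to C2 on the face away from the C4 naphthyl group (held pseudoaxial over the other face by peri strain with the C5 hydroxyl), so that the new C2–H ends trans and the methyl cis to the naphthyl (2S), in line with the trans-selective substitutions known for 4-arylchroman-2-yl cations.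

**Compound list**

1 | 1,8-dimethoxynaphthalene | COc1cccc2cccc(OC)c12 | starting material
2 | 1-bromo-4,5-dimethoxynaphthalene | COc1cccc2c(Br)ccc(OC)c12 | intermediate
3 | 2,6-dihydroxybenzaldehyde | O=Cc1c(O)cccc1O | starting material
4 | 2,6-bis(prop-2-en-1-yloxy)benzaldehyde | O=Cc1c(OCC=C)cccc1OCC=C | intermediate
5 | (4,5-dimethoxynaphthalen-1-yl)lithium (formed in the flask) | COc1cccc2c([Li])ccc(OC)c12 | intermediate
6 | [2,6-bis(prop-2-en-1-yloxy)phenyl](4,5-dimethoxynaphthalen-1-yl)methanol (racemic) | COc1cccc2c(C(O)c3c(OCC=C)cccc3OCC=C)ccc(OC)c12 | intermediate
7 | 2-[(4,5-dimethoxynaphthalen-1-yl)(hydroxy)methyl]benzene-1,3-diol (racemic) | COc1cccc2c(C(O)c3c(O)cccc3O)ccc(OC)c12 | intermediate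
8 | 2-methoxypropene | C=C(C)OC | starting material
9 | 6-[(4,5-dimethoxynaphthalen-1-yl)methylidene]-5-hydroxycyclohexa-2,4-dien-1-one (ortho-quinone methide, formed in the flask; its two alkene geometries interconvert by proton shift between the oxygens) | COc1cccc2c(C=C3C(=O)C=CC=C3O)ccc(OC)c12 | intermediate
10 | (2S,4S)-4-(4,5-dimethoxynaphthalen-1-yl)-2-methoxy-2-methyl-3,4-dihydro-2H-chromen-5-ol | COc1cccc2c([C@@H]3C[C@](OC)(C)Oc4cccc(O)c43)ccc(OC)c12 | intermediate
11 | (4S)-4-(4,5-dimethoxynaphthalen-1-yl)-5-hydroxy-2-methyl-3,4-dihydrochromenylium (C2 oxocarbenium ion, formed in the flask; cation shown) | COc1cccc2c([C@@H]3CC(C)=[O+]c4cccc(O)c43)ccc(OC)c12 | intermediate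
12 | (2S,4S)-4-(4,5-dimethoxynaphthalen-1-yl)-2-methyl-3,4-dihydro-2H-chromen-5-ol (cladonaphchrom B) | COc1cccc2c([C@@H]3C[C@H](C)Oc4cccc(O)c43)ccc(OC)c12 | target

**Step count**

Total steps: 6. Longest linear sequence: 5 steps (steps 1, 3, 4, 5, 6 from 1, or steps 2, 3, 4, 5, 6 from 3).

**Steps most likely to fail**

1. Step 5.
- What may go wrong: enantiofacial discrimination may be weak, because the enol ether offers the phosphate no hydrogen-bond donor and an unselective acid-catalysed pathway can compete. The enol ether can also reversibly ketalise the hydroxyl groups and is consumed by the water released.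
- Fallback: it sets out from 7 and comes back to the route at 11, and so at 12. The 2π partner is changed to an enamide whose N–H binds the phosphoryl oxygen while the acid proton binds the quinone methide, the established two-point arrangement for these cycloadditions. Acetone oxime is converted with iron powder and acetic anhydride into N-(prop-1-en-2-yl)acetamide F1. Reaction of 7 with F1 and TRIP (whichever enantiomer furnishes 4S with this partner) should give the N,O-ketal N-[(4S)-4-(4,5-dimethoxynaphthalen-1-yl)-5-hydroxy-2-methyl-3,4-dihydro-2H-chromen-2-yl]acetamide F2, as either C2 epimer. Dilute aqueous HCl in THF at 0 °C then exchanges the acetamido group for hydroxyl to give the hemiketal (4S)-4-(4,5-dimethoxynaphthalen-1-yl)-2-methyl-3,4-dihydro-2H-chromene-2,5-diol F3. Under the conditions of step 6, F3 ionises to 11 and is reduced to 12.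

2. Step 6.
- What may go wrong: hydride delivery to C2 may show too little facial bias. The endocyclic C2–O1 bond may ionise instead, with reduction to a ring-opened methyl ether. The cation may also be captured by the electron-rich peri carbon of the naphthalene.
- Fallback: it sets out from 10 and comes back at 12. C2 is set by heterogeneous syn-hydrogenation of an alkene instead of by hydride addition to a cation. PPTS (cat.) in toluene at 80 °C with removal of methanol should give (4S)-4-(4,5-dimethoxynaphthalen-1-yl)-2-methyl-4H-chromen-5-ol F4. Hydrogenation of F4 (H2, 1 atm, 10% Pd/C, EtOAc, rt) adds both hydrogens from the face opposite the pseudoaxial naphthyl group and should give 12.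

3. Step 4.
- What may go wrong: the liberated resorcinol ring may be C-allylated by the π-allylpalladium intermediate, the second allyl group may not come off completely, or the free triol may ionise and self-condense on silica.
- Fallback: it sets out from 2 and 3 and comes back at 7, using no protecting groups. Bromide 2 is converted with Mg turnings in THF into (4,5-dimethoxynaphthalen-1-yl)magnesium bromide F5. About 3.5 equiv of F5 is added to unprotected 3 at 0 °C: two equivalents deprotonate the phenols and a third adds to the magnesium-chelated aldehyde. Aqueous work-up gives 7 directly, bypassing 4 and 6, and the crude triol is taken straight into step 5.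

Further compounds
F1 | step 5 | N-(prop-1-en-2-yl)acetamide | C=C(C)NC(C)=O
F2 | step 5 | N-[(4S)-4-(4,5-dimethoxynaphthalen-1-yl)-5-hydroxy-2-methyl-3,4-dihydro-2H-chromen-2-yl]acetamide (either C2 epimer) | COc1cccc2c([C@@H]3CC(C)(NC(C)=O)Oc4cccc(O)c43)ccc(OC)c12
F3 | step 5 | (4S)-4-(4,5-dimethoxynaphthalen-1-yl)-2-methyl-3,4-dihydro-2H-chromene-2,5-diol (either C2 epimer) | COc1cccc2c([C@@H]3CC(C)(O)Oc4cccc(O)c43)ccc(OC)c12
F4 | step 6 | (4S)-4-(4,5-dimethoxynaphthalen-1-yl)-2-methyl-4H-chromen-5-ol | COc1cccc2c([C@@H]3C=C(C)Oc4cccc(O)c43)ccc(OC)c12
F5 | step 4 | (4,5-dimethoxynaphthalen-1-yl)magnesium bromide | COc1cccc2c([Mg]Br)ccc(OC)c12
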